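The rate constants are assumed; no experiment stands behind them.

- Beside a neighbour flask richer in D, this flask asks how much X outlasts its capture by G.

D 0.30 M; G 6.00 mM; time 15 d

    D → J (k1 = 0.151 h⁻¹)
    J → E (k2 = 0.0972 h⁻¹)
    D → L (k3 = 0.893 h⁻¹)
    E ⇌ X (K4 = 2.0, k4 = 0.861 h⁻¹)
    G + X → G.X (k5 = 1.52 L mol⁻¹ h⁻¹)

1. which holds at 15 d: what has brought the reaction to rest, or that it has not come to rest (it is still moving / forward and back rates have come level / all of D has reacted)
2. share of the D used up at 15 d
3. L at 15 d, in percent of the D charged
4. X at 15 d, in percent of the D charged

- the reaction counts as stopped when no species that holds the D changes by six tenths of a point or more over the second half of the time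
- run time (flask): 15 d

- In this flask the capture of X by G has no way back, and the half-life of X by that capture alone, with G as charged, is 3.2 d, shorter than the 15 d of the run. Yet my reckoning below keeps X at a steady level.
- D leaves by two first-order steps, with half-lives of 0.78 h to L and 0.19 d to J, both short against the time. So I reckon the share of D used up at 100%, and the starting rates give L 85.5% and J 14.5%.
- J passes on with a half-life of 0.30 d, short against the time, so this flask gains a pool of 43.4 mM shared by E, X and G.X.
- G, the limiting reagent of the capture, is charged below that pool, so the balance of G says that its whole charge can bind X with E and X left over. The carried quantity is the free pool F, the E plus X remaining once each G has bound one X: 37.4 mM.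
- The half-life of X of 3.2 d is reckoned with G as charged. Seen from G, X near its final level gives G a half-life of 0.762 d, short against the time.
- E and X relax in 0.537 h, shorter than the time, so their equilibrium constant of 2.0 gives X 66.7% of F, which is 8.31% of the D charged.
- The forecast says all of D has reacted, with conversion 100%, L 85.5% (85% to 86%) and X 8.3% (8% to 8.6%), “with nothing still moving in the second half of the run”.
- The simulation gives all of D has reacted, with conversion 100%, L 85.5% and X 8.31%.
- This flask has 0% of its G left at 15.0 d, and X stands at 8.31% at 7.50 d and 8.31% at 150 d, which is 66.7% of F. The neighbour flask, with 0.51 M of D and the same G, has F = 67.8 mM, which reckons X at 8.87% of its D. That neighbour ends with 0% of its G left and G.X at 1.18%, and its X stands at 8.86%.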